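Retrosynthesis: the acetate and acid are adjusted last; the axial C3–OAc goes back to a C3 ketone (kept as a ketal) and the C8=C17 methylene with H-9 goes back to a C8(CH2SiMe3)=C9 allylsilane. The ring B cyclohexene so revealed is cut at C5–C10 and C6–C7 (intramolecular Diels–Alder, with a formyl group on C6 as a removable activator), which opens ring A at the same time.
The open-chain trienal is cut at C5=C6–CHO (cross-metathesis), C9–C11 (Negishi), C8 (ester to 2-silylmethyl diene), C1–C10 (carbocupration of methyl but-2-ynoate) and C3–C4 (acylation of prenylsilane).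
Forward: the chain is built linearly (C3–C4, then C1–C10, then C9–C11), and rings A and B then arise together in one cycloaddition, ring A through the C1–C4 tether and ring B as the new cyclohexene.
Enabling feature: ring B is a six-membered carbocycle whose exocyclic C8 methylene is the allyl-shifted form of a C8=C9 ring alkene. Ring B is therefore the adduct of diene C7=C8–C9=C10 and dienophile C5=C6, and the ring-fusion bond C5–C10 makes the four carbons C1–C4 of ring A the tether.
Stereochemistry: C13 comes from (R)-monomethyl 3-methylglutarate; C5 and C10 from the amine-catalysed endo cycloaddition (alkene geometries plus catalyst face); C9 from axial protonation of the allylsilane anti to the angular methyl; C3 from L-Selectride reduction of the ketone.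

Key step: step 9

Remark: locants are those of the labdane skeleton (decalin C1–C10, side chain C11–C16, C17 on C8, C18 and C19 on C4, C20 on C10) and serve for position only; the structure is read as (3S,5S,9R,10S,13R), a trans-decalin whose 3-acetoxy group is axial and cis to H-5.

Step 1
Reactants: 1 3-bromopropanoyl chloride; 2 trimethyl(3-methylbut-2-en-1-yl)silane
Product: 3 1-bromo-4,4-dimethylhex-5-en-3-one
Conditions: TiCl4, CH2Cl2, −78 °C
Reagents that add atoms: none
Why: Lewis-acid-mediated acylation of an allylsilane (Sakurai-type SE2′ acylation) attacks the γ-carbon of the prenylsilane, so the quaternary C4 and the C5=C6 vinyl group arise together in a ketone that cannot conjugate.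

Step 2
Reactants: 3 1-bromo-4,4-dimethylhex-5-en-3-one
Product: 4 2-(2-bromoethyl)-2-(2-methylbut-3-en-2-yl)-1,3-dioxolane
Conditions: HOCH2CH2OH, p-TsOH (cat.), benzene, reflux (Dean–Stark)
Reagents that add atoms: ethylene glycol, OCCO
Why: Acid-catalysed ketalisation masks the C3 ketone for the organometallic steps and leaves the tether without a stereocentre.

Step 3
Reactants: 4 2-(2-bromoethyl)-2-(2-methylbut-3-en-2-yl)-1,3-dioxolane; 5 methyl but-2-ynoate
Product: 9 methyl (2Z)-2-iodo-3-methyl-5-[2-(2-methylbut-3-en-2-yl)-1,3-dioxolan-2-yl]pent-2-enoate, via Grignard reagent 6 (not isolated), via alkylcopper 7 (not isolated), via alkenylcopper 8 (not isolated)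
Conditions: Mg, THF, 25 °C; CuBr·SMe2, THF, −45 °C; 5, −78 °C; I2, −78 °C
Reagents that add atoms: iodine, II
Why: syn-Carbocupration of the 2-alkynoate by the Grignard-derived alkylcopper, then iodinolysis of the configurationally stable α-cuprio ester at −78 °C with retention, fixes the tetrasubstituted C9=C10 geometry (C1 cis to iodine, C20 methyl cis to the ester carbon C8).

Step 4
Reactants: 9 methyl (2Z)-2-iodo-3-methyl-5-[2-(2-methylbut-3-en-2-yl)-1,3-dioxolan-2-yl]pent-2-enoate
Product: 11 trimethyl{(3Z)-3-iodo-4-methyl-2-methylidene-6-[2-(2-methylbut-3-en-2-yl)-1,3-dioxolan-2-yl]hex-3-en-1-yl}silane, via carbinol 10 (not isolated)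
Conditions: Me3SiCH2MgCl (3 equiv), CeCl3, THF, −78 °C → rt; then SiO2, CH2Cl2, rt
Reagents that add atoms: (trimethylsilyl)methylmagnesium chloride, C[Si](C)(C)C[Mg]Cl
Why: Cerium-mediated double addition of the silylmethyl Grignard reagent to the ester, then Peterson olefination of the bis(silylmethyl)carbinol, turns C8 into the C7=C8(CH2SiMe3) unit before any other ester is present and does not touch the C9=C10 geometry.

Step 5
Reactants: 12 (3R)-5-methoxy-3-methyl-5-oxopentanoic acid [(R)-monomethyl 3-methylglutarate]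
Product: 13 methyl (3R)-5-hydroxy-3-methylpentanoate
Conditions: BH3·SMe2, THF, 0 °C → rt
Reagents that add atoms: none
Why: Borane reduces the free carboxylic acid chemoselectively beside the methyl ester and leaves the chiral-pool C13 centre untouched.

Step 6
Reactants: 13 methyl (3R)-5-hydroxy-3-methylpentanoate
Product: 14 methyl (3S)-5-iodo-3-methylpentanoate
Conditions: I2, PPh3, imidazole, CH2Cl2, 0 °C → rt
Reagents that add atoms: iodine, II
Why: Appel-type iodination of the primary alcohol, done at once to forestall lactonisation; the descriptor changes only because the CIP priorities change.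

Step 7
Reactants: 11 trimethyl{(3Z)-3-iodo-4-methyl-2-methylidene-6-[2-(2-methylbut-3-en-2-yl)-1,3-dioxolan-2-yl]hex-3-en-1-yl}silane; 14 methyl (3S)-5-iodo-3-methylpentanoate
Product: 16 methyl (3R,6E)-3,7-dimethyl-9-[2-(2-methylbut-3-en-2-yl)-1,3-dioxolan-2-yl]-6-[3-(trimethylsilyl)prop-1-en-2-yl]non-6-enoate, via organozinc iodide 15 (not isolated)
Conditions: 14, Zn, LiCl, THF, 40 °C; then 11, Pd(dppf)Cl2 (5 mol%), THF, 50 °C
Reagents that add atoms: none
Why: Zinc insertion and Negishi sp3–sp2 coupling with retention of the alkenyl iodide geometry joins C9 to C11 and completes the diene (C1 tether trans to C8, C20 methyl cis to C8) with the side chain and its C13 centre in place.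

Step 8
Reactants: 16 methyl (3R,6E)-3,7-dimethyl-9-[2-(2-methylbut-3-en-2-yl)-1,3-dioxolan-2-yl]-6-[3-(trimethylsilyl)prop-1-en-2-yl]non-6-enoate
Product: 17 methyl (3R,6E)-3,7-dimethyl-9-{2-[(3E)-2-methyl-5-oxopent-3-en-2-yl]-1,3-dioxolan-2-yl}-6-[3-(trimethylsilyl)prop-1-en-2-yl]non-6-enoate
Conditions: crotonaldehyde (5 equiv), second-generation Hoveyda–Grubbs catalyst (5 mol%), CH2Cl2, 40 °C
Reagents that add atoms: (E)-but-2-enal, C/C=C/C=O
Why: Olefin cross-metathesis of the only monosubstituted alkene with an electron-poor partner should give the thermodynamic (E)-enal, the 1,1-disubstituted diene terminus and the tetrasubstituted alkene being too hindered to enter the cycle.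

Step 9
Reactants: 17 methyl (3R,6E)-3,7-dimethyl-9-{2-[(3E)-2-methyl-5-oxopent-3-en-2-yl]-1,3-dioxolan-2-yl}-6-[3-(trimethylsilyl)prop-1-en-2-yl]non-6-enoate
Product: 18 methyl (5S,6R,10R,13R)-3,3-ethylenedioxy-6-formyl-17-trimethylsilyl-labd-8-en-15-oate (trans-fused decalin, 6-CHO cis to H-5)
Conditions: (2R,5R)-5-benzyl-2-tert-butyl-3-methylimidazolidin-4-one·CF3CO2H (20 mol%), MeCN/H2O (98:2), 0 °C → rt
Reagents that add atoms: none
Why: The amine condenses with the enal to an (E)-iminium ion whose LUMO-lowered C5=C6 bond adds suprafacially to the s-cis C7=C8–C9=C10 diene in a concerted but asynchronous [4+2] cycloaddition (C5–C10 bonding ahead of C6–C7), and hydrolysis of the product iminium releases aldehyde 18 and the catalyst. The closest known reaction type is the imidazolidinone-catalysed enantioselective intramolecular Diels–Alder reaction of 2,8,10-trienals to trans-fused decalin aldehydes (type 1 IMDA). Ring A closes through the four-carbon tether C1–C4 in the fused mode via a chair-like six-membered array, helped by the gem-dimethyl and dioxolane groups on the tether (Thorpe–Ingold effect), and ring B is the cyclohexene made by the cycloaddition itself. The trans relation of H-5 and the C10 methyl follows from the endo orientation of the iminium over the diene together with the (E)-dienophile and the (E)-diene terminus (tether outside, methyl inside); the absolute configuration at C5 and C10 follows from the (2R,5R) catalyst, whose benzyl group covers the Si face of C5 so that the diene adds to the Re face; and the C6 centre (formyl cis to H-5, removed later) follows from the (E)-alkene geometry. The step needs endo over exo and one π-face over the other (regiochemistry is fixed by the tether); both are catalyst-controlled, and because C3 is an achiral ketal carbon and C13 is remote, no substrate bias opposes the catalyst. The allylsilane should be inert to the weakly acidic amine salt and is carried into the adduct as the C8(CH2SiMe3)=C9 unit.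

Step 10
Reactants: 18 methyl (5S,6R,10R,13R)-3,3-ethylenedioxy-6-formyl-17-trimethylsilyl-labd-8-en-15-oate
Product: 19 methyl (5S,10R,13R)-3,3-ethylenedioxy-17-trimethylsilyl-labd-8-en-15-oate
Conditions: RhCl(PPh3)3 (1.1 equiv), PhCN, 130 °C
Reagents that add atoms: none
Why: Tsuji–Wilkinson decarbonylation (insertion into the formyl C–H bond, CO extrusion, C–H reductive elimination) excises the activating carbon and leaves C6 as CH2.

Step 11
Reactants: 19 methyl (5S,10R,13R)-3,3-ethylenedioxy-17-trimethylsilyl-labd-8-en-15-oate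
Product: 21 methyl (5S,9R,10S,13R)-3-oxolabd-8(17)-en-15-oate, via methylidene ketal 20 (not isolated)
Conditions: p-TsOH·H2O, acetone/H2O (10:1), 40 °C
Reagents that add atoms: water, O
Why: SE2′ protodesilylation: the electron-rich allylsilane is protonated at C9 axially, anti to the angular C20 methyl, and loses silicon, which should give H-9 cis to H-5, an equatorial side chain and the C8=C17 methylene (the β-silicon effect makes this far faster than protonation of the product alkene); the same aqueous acid hydrolyses the dioxolane.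

Step 12
Reactants: 21 methyl (5S,9R,10S,13R)-3-oxolabd-8(17)-en-15-oate
Product: 22 methyl (3S,5S,9R,10S,13R)-3-hydroxylabd-8(17)-en-15-oate (3-OH axial)
Conditions: LiBH(s-Bu)3, THF, −78 °C; then H2O
Reagents that add atoms: none
Why: The bulky trialkylborohydride attacks the 4,4-dimethyl-3-ketone of the trans-decalin along the equatorial path and should deliver the axial (3S) alcohol cis to H-5, as is usual for 4,4-dimethyl-3-oxo terpenoids, while the ester survives at −78 °C.

Step 13
Reactants: 22 methyl (3S,5S,9R,10S,13R)-3-hydroxylabd-8(17)-en-15-oate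
Product: 23 (3S,5S,9R,10S,13R)-3-hydroxylabd-8(17)-en-15-oic acid
Conditions: LiOH, THF/MeOH/H2O, rt; then 1 M HCl to pH 3, 0 °C
Reagents that add atoms: lithium hydroxide, [Li+].[OH-]
Why: Saponification of the unhindered methyl ester before acetylation, so that no ester has to be cleaved beside the acetate; no stereocentre is epimerisable.

Step 14
Reactants: 23 (3S,5S,9R,10S,13R)-3-hydroxylabd-8(17)-en-15-oic acid
Product: 25 (3R)-5-[(1R,4aS,6S,8aS)-6-acetoxy-5,5,8a-trimethyl-2-methylidenedecahydronaphthalen-1-yl]-3-methylpentanoic acid, via mixed anhydride 24 (not isolated)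
Conditions: Ac2O, DMAP, pyridine, 40 °C; then H2O/THF, rt
Reagents that add atoms: acetic anhydride, CC(=O)OC(C)=O
Why: DMAP-catalysed acetylation of the hindered axial alcohol; the mixed anhydride formed at the carboxyl group is hydrolysed in the aqueous work-up to give the target.

Compound list
1 | 3-bromopropanoyl chloride | O=C(Cl)CCBr | starting material
2 | trimethyl(3-methylbut-2-en-1-yl)silane | CC(C)=CC[Si](C)(C)C | starting material
3 | 1-bromo-4,4-dimethylhex-5-en-3-one | BrCCC(=O)C(C)(C)C=C | intermediate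
4 | 2-(2-bromoethyl)-2-(2-methylbut-3-en-2-yl)-1,3-dioxolane | BrCCC1(OCCO1)C(C)(C)C=C | intermediate
5 | methyl but-2-ynoate | CC#CC(=O)OC | starting material
6 | {2-[2-(2-methylbut-3-en-2-yl)-1,3-dioxolan-2-yl]ethyl}magnesium bromide (not isolated) | Br[Mg]CCC1(OCCO1)C(C)(C)C=C | intermediate
7 | {2-[2-(2-methylbut-3-en-2-yl)-1,3-dioxolan-2-yl]ethyl}copper, as its MgBr2 complex (not isolated) | [Cu]CCC1(OCCO1)C(C)(C)C=C | intermediate
8 | alkenylcopper from syn-addition of 7 to 5, copper on C9 cis to the C1 chain (not isolated) | COC(=O)/C([Cu])=C(\C)CCC1(OCCO1)C(C)(C)C=C | intermediate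
9 | methyl (2Z)-2-iodo-3-methyl-5-[2-(2-methylbut-3-en-2-yl)-1,3-dioxolan-2-yl]pent-2-enoate | COC(=O)/C(I)=C(\C)CCC1(OCCO1)C(C)(C)C=C | intermediate
10 | (3Z)-3-iodo-4-methyl-6-[2-(2-methylbut-3-en-2-yl)-1,3-dioxolan-2-yl]-1-(trimethylsilyl)-2-[(trimethylsilyl)methyl]hex-3-en-2-ol (not isolated) | C[Si](C)(C)CC(O)(C[Si](C)(C)C)/C(I)=C(\C)CCC1(OCCO1)C(C)(C)C=C | intermediate
11 | trimethyl{(3Z)-3-iodo-4-methyl-2-methylidene-6-[2-(2-methylbut-3-en-2-yl)-1,3-dioxolan-2-yl]hex-3-en-1-yl}silane | C=C(C[Si](C)(C)C)/C(I)=C(\C)CCC1(OCCO1)C(C)(C)C=C | intermediate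
12 | (3R)-5-methoxy-3-methyl-5-oxopentanoic acid | COC(=O)C[C@H](C)CC(=O)O | starting material
13 | methyl (3R)-5-hydroxy-3-methylpentanoate | COC(=O)C[C@H](C)CCO | intermediate
14 | methyl (3S)-5-iodo-3-methylpentanoate | COC(=O)C[C@H](C)CCI | intermediate
15 | [(3S)-5-methoxy-3-methyl-5-oxopentyl]zinc iodide (not isolated) | COC(=O)C[C@H](C)CC[Zn]I | intermediate
16 | methyl (3R,6E)-3,7-dimethyl-9-[2-(2-methylbut-3-en-2-yl)-1,3-dioxolan-2-yl]-6-[3-(trimethylsilyl)prop-1-en-2-yl]non-6-enoate | COC(=O)C[C@H](C)CC/C(C(=C)C[Si](C)(C)C)=C(/C)CCC1(OCCO1)C(C)(C)C=C | intermediate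
17 | methyl (3R,6E)-3,7-dimethyl-9-{2-[(3E)-2-methyl-5-oxopent-3-en-2-yl]-1,3-dioxolan-2-yl}-6-[3-(trimethylsilyl)prop-1-en-2-yl]non-6-enoate | COC(=O)C[C@H](C)CC/C(C(=C)C[Si](C)(C)C)=C(/C)CCC1(OCCO1)C(C)(C)/C=C/C=O | intermediate
18 | methyl (5S,6R,10R,13R)-3,3-ethylenedioxy-6-formyl-17-trimethylsilyl-labd-8-en-15-oate | COC(=O)C[C@H](C)CCC1=C(C[Si](C)(C)C)C[C@@H](C=O)[C@@H]2C(C)(C)C3(OCCO3)CC[C@@]12C | intermediate
19 | methyl (5S,10R,13R)-3,3-ethylenedioxy-17-trimethylsilyl-labd-8-en-15-oate | COC(=O)C[C@H](C)CCC1=C(C[Si](C)(C)C)CC[C@@H]2C(C)(C)C3(OCCO3)CC[C@@]12C | intermediate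
20 | methyl (5S,9R,10S,13R)-3,3-ethylenedioxylabd-8(17)-en-15-oate (not isolated) | C=C1CC[C@@H]2C(C)(C)C3(OCCO3)CC[C@@]2(C)[C@@H]1CC[C@@H](C)CC(=O)OC | intermediate
21 | methyl (5S,9R,10S,13R)-3-oxolabd-8(17)-en-15-oate | C=C1CC[C@@H]2C(C)(C)C(=O)CC[C@@]2(C)[C@@H]1CC[C@@H](C)CC(=O)OC | intermediate
22 | methyl (3S,5S,9R,10S,13R)-3-hydroxylabd-8(17)-en-15-oate | C=C1CC[C@@H]2C(C)(C)[C@@H](O)CC[C@@]2(C)[C@@H]1CC[C@@H](C)CC(=O)OC | intermediate
23 | (3S,5S,9R,10S,13R)-3-hydroxylabd-8(17)-en-15-oic acid | C=C1CC[C@@H]2C(C)(C)[C@@H](O)CC[C@@]2(C)[C@@H]1CC[C@@H](C)CC(=O)O | intermediate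
24 | mixed acetic anhydride of the 3-O-acetyl acid (not isolated) | C=C1CC[C@@H]2C(C)(C)[C@@H](OC(C)=O)CC[C@@]2(C)[C@@H]1CC[C@@H](C)CC(=O)OC(C)=O | intermediate
25 | (3R)-5-[(1R,4aS,6S,8aS)-6-acetoxy-5,5,8a-trimethyl-2-methylidenedecahydronaphthalen-1-yl]-3-methylpentanoic acid | C=C1CC[C@@H]2C(C)(C)[C@@H](OC(C)=O)CC[C@@]2(C)[C@@H]1CC[C@@H](C)CC(=O)O | target

Total step count: 14. Longest linear sequence: 12 steps (steps 1–4 and 7–14); steps 5 and 6 make the side-chain iodide in parallel.

Steps most likely to fail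

Step 9. The bond between C5 (next to the quaternary C4) and the fully substituted diene terminus C10 must form first, and the inside methyl group twists the diene out of the s-cis plane. The cycloaddition may therefore be slow, an uncatalysed background reaction may erode endo and facial control, and the developing 1,3-diaxial methyl–methyl contact may favour the cis-fused mode. The new aldehyde could also be attacked by the allylsilane under acid. Fallback with a covalently bound auxiliary: triene 16 is cross-metathesised with (4R)-3-acryloyl-4-benzyl-1,3-oxazolidin-2-one to the enoyl imide F1. Me2AlCl in CH2Cl2 at −30 °C then brings about the chelate-controlled endo cycloaddition (the benzyl group shields the same face as the catalyst) to the imide cycloadduct F2. LiSEt in THF at 0 °C gives the ethyl thioester F3, and Et3SiH with Pd on carbon (Fukuyama reduction) gives aldehyde 18, where the route is rejoined.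

Step 8. Metathesis may engage the conjugated diene terminus or be slowed at the neopentyl-type vinyl group in its presence, which would give truncated or ring-closed products. Fallback that installs the enal before the diene exists: iodo enoate 9, whose vinyl group is its only metathesis-active alkene, is treated with crotonaldehyde and the same catalyst to give the enal F4. HC(OMe)3 and PPTS in MeOH protect it as the dimethyl acetal F5. Me3SiCH2MgCl with CeCl3 gives the carbinol F6, which silica gel converts into the iodo diene acetal F7. Negishi coupling with organozinc iodide 15 gives the triene acetal F8, and PPTS in wet acetone at room temperature (the hindered C3 dioxolane stays) releases trienal 17, where the route is rejoined.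

Step 10. Decarbonylation of the hindered secondary aldehyde may stop short, or the alkylrhodium hydride may undergo β-hydride elimination to an alkene. Fallback by radical decarboxylation: aldehyde 18 is oxidised (NaClO2, NaH2PO4, 2-methylbut-2-ene, t-BuOH/H2O) to the carboxylic acid F9. DCC and N-hydroxypyridine-2-thione convert it into the thiohydroxamate ester F10, and t-BuSH under visible light in benzene gives 19, where the route is rejoined.

Further compounds
F1 | step 9 | methyl (3R,6E)-9-{2-[(3E)-5-[(4R)-4-benzyl-2-oxo-1,3-oxazolidin-3-yl]-2-methyl-5-oxopent-3-en-2-yl]-1,3-dioxolan-2-yl}-3,7-dimethyl-6-[3-(trimethylsilyl)prop-1-en-2-yl]non-6-enoate | COC(=O)C[C@H](C)CC/C(C(=C)C[Si](C)(C)C)=C(/C)CCC1(OCCO1)C(C)(C)/C=C/C(=O)N1[C@H](Cc2ccccc2)COC1=O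
F2 | step 9 | analogue of 18 in which the 6-formyl group is replaced by the (4R)-4-benzyl-2-oxo-1,3-oxazolidine-3-carbonyl group | COC(=O)C[C@H](C)CCC1=C(C[Si](C)(C)C)C[C@@H](C(=O)N4[C@H](Cc5ccccc5)COC4=O)[C@@H]2C(C)(C)C3(OCCO3)CC[C@@]12C
F3 | step 9 | analogue of 18 in which the 6-formyl group is replaced by the (ethylsulfanyl)carbonyl group | COC(=O)C[C@H](C)CCC1=C(C[Si](C)(C)C)C[C@@H](C(=O)SCC)[C@@H]2C(C)(C)C3(OCCO3)CC[C@@]12C
F4 | step 8 | methyl (2Z)-2-iodo-3-methyl-5-{2-[(3E)-2-methyl-5-oxopent-3-en-2-yl]-1,3-dioxolan-2-yl}pent-2-enoate | COC(=O)/C(I)=C(\C)CCC1(OCCO1)C(C)(C)/C=C/C=O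
F5 | step 8 | methyl (2Z)-5-{2-[(3E)-5,5-dimethoxy-2-methylpent-3-en-2-yl]-1,3-dioxolan-2-yl}-2-iodo-3-methylpent-2-enoate | COC(=O)/C(I)=C(\C)CCC1(OCCO1)C(C)(C)/C=C/C(OC)OC
F6 | step 8 | (3Z)-6-{2-[(3E)-5,5-dimethoxy-2-methylpent-3-en-2-yl]-1,3-dioxolan-2-yl}-3-iodo-4-methyl-1-(trimethylsilyl)-2-[(trimethylsilyl)methyl]hex-3-en-2-ol | C[Si](C)(C)CC(O)(C[Si](C)(C)C)/C(I)=C(\C)CCC1(OCCO1)C(C)(C)/C=C/C(OC)OC
F7 | step 8 | {(3Z)-6-{2-[(3E)-5,5-dimethoxy-2-methylpent-3-en-2-yl]-1,3-dioxolan-2-yl}-3-iodo-4-methyl-2-methylidenehex-3-en-1-yl}trimethylsilane | C=C(C[Si](C)(C)C)/C(I)=C(\C)CCC1(OCCO1)C(C)(C)/C=C/C(OC)OC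
F8 | step 8 | methyl (3R,6E)-9-{2-[(3E)-5,5-dimethoxy-2-methylpent-3-en-2-yl]-1,3-dioxolan-2-yl}-3,7-dimethyl-6-[3-(trimethylsilyl)prop-1-en-2-yl]non-6-enoate | COC(=O)C[C@H](C)CC/C(C(=C)C[Si](C)(C)C)=C(/C)CCC1(OCCO1)C(C)(C)/C=C/C(OC)OC
F9 | step 10 | analogue of 18 in which the 6-formyl group is replaced by a carboxyl group | COC(=O)C[C@H](C)CCC1=C(C[Si](C)(C)C)C[C@@H](C(=O)O)[C@@H]2C(C)(C)C3(OCCO3)CC[C@@]12C
F10 | step 10 | 2-thioxopyridin-1(2H)-yl ester of acid F9 | COC(=O)C[C@H](C)CCC1=C(C[Si](C)(C)C)C[C@@H](C(=O)On4ccccc4=S)[C@@H]2C(C)(C)C3(OCCO3)CC[C@@]12C
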